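**Plan**

- Retrosynthesis: cut first the bond between C1 (the ring carbon that carries the pendant veratryl group) and C8a of ring A (the dimethoxybenzo ring), and rehydrate the C3=C4 alkene to a benzylic carbinol. This opens ring B (the carbocycle fused to ring A) to a C2-symmetric 1,4-diaryl-2,3-dimethylbutane-1,4-diol.
- Cut next both aryl–carbinol carbon bonds (aryllithium plus a derivative of (2R,3R)-2,3-dimethylsuccinic acid), and last the central C2–C3 bond, which leaves two propanoyl units on an oxazolidinone auxiliary.
- Forward: the four-carbon chain is joined first by oxidative enolate dimerisation, the two veratryl rings are attached, and ring B closes last in an acid-triggered cascade modelled on the presumed biosynthesis of aryltetralin lignans from diaryl-dimethylbutane and tetrahydrofuran lignans.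
- Enabling feature: each veratryl ring is both acceptor and donor. Its 4-methoxy group stabilises a cation on the attached benzylic carbon (future C1 and C4). Its 3-methoxy group activates the ring carbon para to it (future C8a), which is separated from the far benzylic carbon by four atoms, so a six-membered ring results.
- Stereochemistry: both methyl-bearing centres are set (R,R) by the auxiliary; one survives as C2 and its twin is consumed in the alkene. C1 is set in the ring closure, trans to the C2 methyl.

Key step: step 6

Remark: locants follow the naphthalene numbering of the target (C1 aryl-bearing, C2 methyl-bearing stereocentre, C3=C4 alkene, C4a/C8a ring fusion); the carbinol centres of 9, the aryl-bearing centres of 10 and the carbinol centre of 11 arise as epimer mixtures and are written without descriptors, since all of them are destroyed before 12.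

**Route**

Step 1
Reactants: 1 (4S)-4-isopropyl-3-propanoyl-1,3-oxazolidin-2-one (two molecules)
Product: 3 (2R,3R)-1,4-bis[(4S)-4-isopropyl-2-oxo-1,3-oxazolidin-3-yl]-2,3-dimethylbutane-1,4-dione, via lithium Z-enolate 2 (not isolated)
Conditions: LiN(i-Pr)2 (1.1 equiv), THF, −78 °C; then TiCl4 (1.1 equiv), −78 → 0 °C
Reagents that add atoms: none
Why: Oxidative enolate homocoupling of an Evans N-acyloxazolidinone, in which tetravalent titanium oxidises the chelated Z-enolate (and becomes trivalent titanium) and both new stereocentres are set R by the auxiliary, whose isopropyl group blocks one face of each partner so that the C–C bond forms on the open face of both, the same face that electrophiles take in Evans alkylations.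

Step 2
Reactants: 3 (2R,3R)-1,4-bis[(4S)-4-isopropyl-2-oxo-1,3-oxazolidin-3-yl]-2,3-dimethylbutane-1,4-dione
Product: 4 (2R,3R)-2,3-dimethylbutanedioic acid
Conditions: LiOH, 30% H2O2, THF/H2O, 0 °C; then aq. Na2SO3; then HCl to pH 1, extraction
Reagents that add atoms: hydrogen peroxide, OO (used as lithium hydroperoxide, formed in the flask with lithium hydroxide, [Li+].[OH-]; it supplies the hydroxyl oxygen of each carboxyl group)
Why: Auxiliary cleavage with lithium hydroperoxide, whose attack is selective for the exocyclic imide carbonyl even in hindered imides and which is too weakly basic to enolise the substrate, so the two stereocentres should be untouched and the oxazolidinone can be recovered.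

Step 3
Reactants: 4 (2R,3R)-2,3-dimethylbutanedioic acid
Product: 5 (2R,3R)-N1,N4-dimethoxy-N1,N4,2,3-tetramethylbutanediamide
Conditions: MeNH(OMe)·HCl (2.5 equiv), EDC·HCl (2.5 equiv), HOBt (0.2 equiv), N-methylmorpholine (6 equiv), CH2Cl2, 0 °C → rt
Reagents that add atoms: N,O-dimethylhydroxylamine hydrochloride, CNOC.Cl
Why: Carbodiimide amide coupling to the bis-Weinreb amide (through the HOBt ester or a transient cyclic anhydride), in which the trans-dimethyl arrangement is also the thermodynamically preferred one in the transient anhydride, so the (2R,3R) configuration should be kept.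

Step 4
Reactants: 5 (2R,3R)-N1,N4-dimethoxy-N1,N4,2,3-tetramethylbutanediamide; 6 4-bromo-1,2-dimethoxybenzene
Product: 8 (2R,3R)-1,4-bis(3,4-dimethoxyphenyl)-2,3-dimethylbutane-1,4-dione, via aryllithium 7 (not isolated)
Conditions: 6 (2.6 equiv), n-BuLi (2.5 equiv), THF, −78 °C; then 5, −78 → 0 °C; cold 1 M HCl quench
Reagents that add atoms: none
Why: Weinreb ketone synthesis, in which bromine–lithium exchange gives aryllithium 7 and the five-membered lithium chelate of each tetrahedral adduct survives until the quench, so that no over-addition occurs and the α-stereocentres never meet base at the ketone stage.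

Step 5
Reactants: 8 (2R,3R)-1,4-bis(3,4-dimethoxyphenyl)-2,3-dimethylbutane-1,4-dione
Product: 9 (2R,3R)-1,4-bis(3,4-dimethoxyphenyl)-2,3-dimethylbutane-1,4-diol (carbinol epimers)
Conditions: LiAlH4 (1.5 equiv), THF, −78 → 0 °C; H2O, aq. NaOH work-up
Reagents that add atoms: none
Why: Hydride reduction of the aryl ketones with LiAlH4 at low temperature should be faster than enolisation, so C2 and C3 are kept, and the two new carbinol centres need no control because both are ionised in step 6.

Step 6
Reactants: 9 (2R,3R)-1,4-bis(3,4-dimethoxyphenyl)-2,3-dimethylbutane-1,4-diol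
Product: 12 (1R,2S)-1-(3,4-dimethoxyphenyl)-6,7-dimethoxy-2,3-dimethyl-1,2-dihydronaphthalene, via tetrahydrofuran 10 (not isolated), via tetralol 11 (not isolated)
Conditions: CF3CO2H (10 equiv), CH2Cl2 (0.01 M), 0 → 23 °C, run until 10 is consumed; aq. NaHCO3 quench
Reagents that add atoms: none
Why: Acid ionises either of the two homotopic benzylic carbinols of 9 (directly, or after fast reversible closure to tetrahydrofuran 10, which reopens under the same acid) to a benzylic cation that the 4-methoxy group stabilises as a quinone-methide-type oxocarbenium ion; the far veratryl ring attacks it through the ring carbon para to its 3-methoxy group (intramolecular Friedel–Crafts alkylation) to give tetralol 11, whose remaining benzylic carbinol (para to the 7-methoxy group) ionises in turn and loses the only β-proton, at C3, to give the C3=C4 styrene of 12. The closest known reaction type is the acid-promoted conversion of 2,5-diaryl-3,4-dimethyltetrahydrofuran lignans and the related diols into aryltetralin and aryldihydronaphthalene lignans, which is also the presumed biosynthetic ring closure. The one ring formed, ring B, is six-membered and closes 6-exo-trig with respect to the cationic carbon, the attacking arene π bond lying inside the new ring. The one new stereocentre, C1, is controlled by the substrate: in the half-chair transition state the pendant aryl group, the C2 methyl and the C3 methyl are all pseudo-equatorial, which places the aryl group trans to the C2 methyl and gives (1R,2S) from the (2R,3R) chain. The step needs ring closure to outrun proton loss from the open cation (secured by the electron-rich ring held in reach for a six-membered transition state), attack para and not ortho to the methoxy group (secured by the crowding of the position between chain and methoxy group), and one enantiomer whichever carbinol ionises first (secured by the C2 symmetry of 9, the second methyl-bearing centre being consumed in the alkene); the irreversible C–C bond formation drains the reversible ether formation.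

**Compound list**

1 | (4S)-4-isopropyl-3-propanoyl-1,3-oxazolidin-2-one | CCC(=O)N1[C@@H](C(C)C)COC1=O | starting material
2 | lithium (Z)-enolate of 1 | C/C=C(\O[Li])N1[C@@H](C(C)C)COC1=O | intermediate
3 | (2R,3R)-1,4-bis[(4S)-4-isopropyl-2-oxo-1,3-oxazolidin-3-yl]-2,3-dimethylbutane-1,4-dione | CC(C)[C@H]1COC(=O)N1C(=O)[C@H](C)[C@@H](C)C(=O)N1[C@@H](C(C)C)COC1=O | intermediate
4 | (2R,3R)-2,3-dimethylbutanedioic acid | OC(=O)[C@H](C)[C@@H](C)C(=O)O | intermediate
5 | (2R,3R)-N1,N4-dimethoxy-N1,N4,2,3-tetramethylbutanediamide | CON(C)C(=O)[C@H](C)[C@@H](C)C(=O)N(C)OC | intermediate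
6 | 4-bromo-1,2-dimethoxybenzene | COc1ccc(Br)cc1OC | starting material
7 | (3,4-dimethoxyphenyl)lithium | COc1ccc([Li])cc1OC | intermediate
8 | (2R,3R)-1,4-bis(3,4-dimethoxyphenyl)-2,3-dimethylbutane-1,4-dione | COc1ccc(C(=O)[C@H](C)[C@@H](C)C(=O)c2ccc(OC)c(OC)c2)cc1OC | intermediate
9 | (2R,3R)-1,4-bis(3,4-dimethoxyphenyl)-2,3-dimethylbutane-1,4-diol, carbinol epimers | COc1ccc(C(O)[C@H](C)[C@@H](C)C(O)c2ccc(OC)c(OC)c2)cc1OC | intermediate
10 | (3R,4R)-2,5-bis(3,4-dimethoxyphenyl)-3,4-dimethyloxolane, C2/C5 epimers | COc1ccc(C2OC(c3ccc(OC)c(OC)c3)[C@H](C)[C@H]2C)cc1OC | intermediate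
11 | (2R,3S,4R)-4-(3,4-dimethoxyphenyl)-6,7-dimethoxy-2,3-dimethyl-1,2,3,4-tetrahydronaphthalen-1-ol, C1 epimers | COc1ccc([C@@H]2c3cc(OC)c(OC)cc3C(O)[C@H](C)[C@H]2C)cc1OC | intermediate
12 | (1R,2S)-1-(3,4-dimethoxyphenyl)-6,7-dimethoxy-2,3-dimethyl-1,2-dihydronaphthalene | COc1ccc([C@@H]2c3cc(OC)c(OC)cc3C=C(C)[C@H]2C)cc1OC | target

**Summary**

Total step count: 6. Longest linear sequence: 6 steps (1 → 12).

**Steps most likely to fail**

Step 6. Proton loss from the open-chain benzylic cation before ring closure would erode the C2 configuration, and the acid may isomerise or dimerise the styrene product. The fallback sets out from diacid 4 and comes back at tetralol 11, now isolated, whose dehydration is the last event of step 6 and needs only a catalytic acid. Acetyl chloride should close 4 to (3R,4R)-3,4-dimethyloxolane-2,5-dione F1. Two equivalents of aryllithium 7 at −78 °C, then acidic work-up, should give the lactone (3R,4R)-5,5-bis(3,4-dimethoxyphenyl)-3,4-dimethyloxolan-2-one F2. Hydrogenolysis of its doubly benzylic C–O bond (H2, Pd/C, AcOH) should give (2R,3S)-4,4-bis(3,4-dimethoxyphenyl)-2,3-dimethylbutanoic acid F3. Intramolecular Friedel–Crafts acylation ((CF3CO)2O, CH2Cl2) onto one of the two diastereotopic aryl groups should give (2R,3S,4R)-4-(3,4-dimethoxyphenyl)-6,7-dimethoxy-2,3-dimethyl-3,4-dihydronaphthalen-1(2H)-one F4, with the remaining aryl group trans to the neighbouring methyl group. NaBH4 in MeOH should then give 11. Ring B is closed here through an acylium ion at the other end of the chain, so no secondary benzylic cation next to C2 is formed, and the centre α to the ketone is the one that ends in the alkene.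

Step 1. The oxidative coupling may stall or lose facial control on one partner, which would give the (2R,3S) dimer. The fallback sets out from 1 and comes back at 4. Methyl (R)-lactate and (CF3SO2)2O/2,6-lutidine should give methyl (2R)-2-(trifluoromethylsulfonyloxy)propanoate F5. Enolate 2 should displace its triflate with inversion, under auxiliary control at the enolate carbon, to give methyl (2R,3R)-4-[(4S)-4-isopropyl-2-oxo-1,3-oxazolidin-3-yl]-2,3-dimethyl-4-oxobutanoate F6. LiOH/H2O2 followed by LiOH should hydrolyse imide and ester to 4. The two centres are then set by two independent, known two-electron events instead of one radical coupling.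

Step 4. The second aryl addition to the hindered bis-amide may be incomplete, and the strongly basic aryllithium may enolise and epimerise the substrate. The fallback sets out from 3 and comes back at 8. EtSLi (EtSH, n-BuLi, THF, 0 °C) should cleave both auxiliaries to give S,S-diethyl (2R,3R)-2,3-dimethylbutanebis(thioate) F7. A base-free Liebeskind–Srogl coupling with 3,4-dimethoxyphenylboronic acid (Pd2(dba)3, tri(2-furyl)phosphine, Cu(O2CC4H3S), the thiophene-2-carboxylate of monovalent copper, THF, 50 °C) should then give diketone 8.

**Further compounds**

F1 | step 6 | (3R,4R)-3,4-dimethyloxolane-2,5-dione | O=C1OC(=O)[C@H](C)[C@H]1C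
F2 | step 6 | (3R,4R)-5,5-bis(3,4-dimethoxyphenyl)-3,4-dimethyloxolan-2-one | COc1ccc(C2(c3ccc(OC)c(OC)c3)OC(=O)[C@H](C)[C@H]2C)cc1OC
F3 | step 6 | (2R,3S)-4,4-bis(3,4-dimethoxyphenyl)-2,3-dimethylbutanoic acid | COc1ccc(C(c2ccc(OC)c(OC)c2)[C@H](C)[C@@H](C)C(=O)O)cc1OC
F4 | step 6 | (2R,3S,4R)-4-(3,4-dimethoxyphenyl)-6,7-dimethoxy-2,3-dimethyl-3,4-dihydronaphthalen-1(2H)-one | COc1ccc([C@@H]2c3cc(OC)c(OC)cc3C(=O)[C@H](C)[C@H]2C)cc1OC
F5 | step 1 | methyl (2R)-2-(trifluoromethylsulfonyloxy)propanoate | C[C@@H](OS(=O)(=O)C(F)(F)F)C(=O)OC
F6 | step 1 | methyl (2R,3R)-4-[(4S)-4-isopropyl-2-oxo-1,3-oxazolidin-3-yl]-2,3-dimethyl-4-oxobutanoate | COC(=O)[C@H](C)[C@@H](C)C(=O)N1[C@@H](C(C)C)COC1=O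
F7 | step 4 | S,S-diethyl (2R,3R)-2,3-dimethylbutanebis(thioate) | CCSC(=O)[C@H](C)[C@@H](C)C(=O)SCC
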